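**Assumption:** the side chain is (2E,6E)-farnesyl as drawn and is bought as (2E,6E)-farnesyl bromide; the target is the (1R,5R,6R) enantiomer. Ring numbering below follows the target: C1 = C=O, C2 = farnesyl-bearing oxirane carbon, C3 = oxirane CH, C4 = CHOH, C5 = C–Et, C6 = =CH.

## Retrosynthetic overview

1. Target ⇐ Saegusa–Ito dehydrogenation (C5=C6) of epoxy ketone 16; oxirane ⇐ hydroxyl-directed nucleophilic epoxidation of hydroxy-enone 14.
2. 14 ⇐ retro-Diels–Alder of tricycle 13; farnesyl (enolate C-alkylation at C2) and ethyl (cuprate at C5) are installed while C2=C3 is locked as a norbornene.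
3. Tricycle ⇐ Diels–Alder of cyclopentadiene with enone 6, then E1cB opening of the acetonide. This gives a masked 4-hydroxycyclohexa-2,5-dienone that cannot aromatise.
4. Enone 6 ⇐ (−)-quinic acid in four steps; quinic C4 becomes target C4 and is the only purchased stereocentre kept.
5. Ring order: cyclohexane (from quinic acid) → norbornene (Diels–Alder, temporary) → oxirane (step 10).

## Route

**Step 1**
Reactants: 1 (−)-quinic acid; 2 2,2-dimethoxypropane
Product: 3, quinic acid 1,5-lactone 3,4-acetonide
Conditions: TsOH (cat.), acetone, reflux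
Reagents that add atoms: 2,2-dimethoxypropane, COC(C)(C)OC
Why: Acid-catalysed lactonisation/acetalisation; the cis-3,4-diol forms the dioxolane and the 5-OH (cis to CO2H) closes the lactone, with no stereocentre touched.

**Step 2**
Reactants: 3
Product: 4, 1-(hydroxymethyl)cyclohexane-1,5-diol 3,4-acetonide (quinic configurations retained)
Conditions: NaBH4, EtOH, 0 °C → rt
Reagents that add atoms: none
Why: Hydride reduction of the strained lactone to the primary alcohol, unmasking a 1,2-diol at C1.

**Step 3**
Reactants: 4
Product: 5, (3R,4S,5R)-5-hydroxy-3,4-(isopropylidenedioxy)cyclohexan-1-one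
Conditions: NaIO4, pH 7 phosphate buffer, 0 °C
Reagents that add atoms: none
Why: Malaprade glycol cleavage of the tertiary/primary 1,2-diol gives the ketone (target C1) and removes the carboxyl carbon.

**Step 4**
Reactants: 5
Product: 6, (4S,5R)-4,5-(isopropylidenedioxy)cyclohex-2-en-1-one
Conditions: MsCl, Et3N, CH2Cl2, 0 °C
Reagents that add atoms: none
Why: Mesylation and E1cB elimination of the β-hydroxy ketone; the mesylate leaves in preference to the acetonide oxygen.

**Step 5**
Reactants: 6; 7 cyclopentadiene (freshly cracked)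
Product: 8, endo Diels–Alder adduct (cis-fused norbornene on C2/C3, on the face anti to the acetonide)
Conditions: Et2AlCl, CH2Cl2, −78 °C
Reagents that add atoms: cyclopentadiene, C1C=CC=C1
Why: Lewis-acid-promoted suprafacial [4+2] cycloaddition, endo and anti to the dioxolane; it locks C2=C3 so the ring cannot aromatise and makes C2 an enolisable ring-fusion carbon. All new centres are temporary.

**Step 6**
Reactants: 8
Product: 9, tricyclic 4-hydroxy-enone (C5=C6 enone, free C4–OH on the convex face)
Conditions: DBU, THF, 0 °C → rt; aq. NH4Cl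
Reagents that add atoms: none
Why: E1cB β-elimination of the acetonide oxygen on C5 (acetone lost on work-up) gives the γ-hydroxy enone; C4 keeps the quinic acid configuration.

**Step 7**
Reactants: 9; 10 (2E,6E)-farnesyl bromide
Product: 11, tricyclic enone carrying farnesyl on the ring-fusion carbon C2
Conditions: LDA (2.2 equiv), THF/DMPU, −78 °C; then 10, −78 → −30 °C
Reagents that add atoms: farnesyl bromide, BrC/C=C(\C)CC/C=C(\C)CCC=C(C)C
Why: α′-Alkylation of the kinetic cross-conjugated lithium dienolate (as the alkoxide dianion); SN2 at the primary allylic bromide from the exo face keeps the E,E geometry, and the quaternary centre is temporary.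

**Step 8**
Reactants: 11; 12 ethylmagnesium bromide
Product: 13, tricyclic ketone with ethyl at C5
Conditions: EtMgBr (3 equiv), CuBr·SMe2 (10 mol %), TMSCl, THF, −78 °C; then 1 M HCl
Reagents that add atoms: ethylmagnesium bromide, CC[Mg]Br
Why: Cu-catalysed, TMSCl-accelerated conjugate addition puts ethyl on the enone β-carbon from the convex face; this centre is erased in step 11, so its configuration is immaterial.

**Step 9**
Reactants: 13
Product: 14, (4R,5R)-5-ethyl-4-hydroxy-2-[(2E,6E)-farnesyl]cyclohex-2-en-1-one
Conditions: Ph2O, 250 °C, 15 min (or flash vacuum pyrolysis, 450 °C)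
Reagents that add atoms: none
Why: Retro-Diels–Alder cycloreversion expels cyclopentadiene and regenerates C2=C3 as the 2-farnesyl enone; C4 is untouched.

**Step 10**
Reactants: 14; 15 tert-butyl hydroperoxide
Product: 16, (1R,4R,5R,6R)-4-ethyl-5-hydroxy-1-farnesyl-7-oxabicyclo[4.1.0]heptan-2-one
Conditions: t-BuOOH, Triton B (cat.), toluene/THF, 0 °C
Reagents that add atoms: tert-butyl hydroperoxide, CC(C)(C)OO
Why: Weitz–Scheffer nucleophilic epoxidation touches only the enone (the farnesyl alkenes are inert); the free C4–OH hydrogen-bonds the peroxide anion and delivers it to its own face, so both oxirane centres are set syn to the quinic-acid-derived carbinol.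

**Step 11**
Reactants: 16
Product: 17, target, (1R,5R,6R)-4-ethyl-5-hydroxy-1-[(2E,6E)-farnesyl]-7-oxabicyclo[4.1.0]hept-3-en-2-one
Conditions: LDA (2.2 equiv), TMSCl, THF, −78 °C; then Pd(OAc)2, MeCN, rt; citric acid, MeOH
Reagents that add atoms: none
Why: Saegusa–Ito oxidation; only C6 has enolisable hydrogens (C2 is a quaternary oxirane carbon), so the silyl enol ether gives the C5=C6 enone, and the syn epoxy-alkoxide cannot undergo Payne rearrangement.

## Compound list

1 | (−)-quinic acid | C1[C@H]([C@H]([C@@H](C[C@@]1(C(=O)O)O)O)O)O | starting material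
2 | 2,2-dimethoxypropane | COC(C)(C)OC | starting material
3 | quinic acid 1,5-lactone 3,4-acetonide | C1[C@H]([C@H]([C@@H](C[C@@]1(C2=O)O)O2)O3)OC3(C)C | intermediate
4 | 1-(hydroxymethyl)cyclohexane-1,5-diol 3,4-acetonide | C1[C@H]([C@H]([C@@H](C[C@@]1(CO)O)O)O2)OC2(C)C | intermediate
5 | (3R,4S,5R)-5-hydroxy-3,4-(isopropylidenedioxy)cyclohexanone | C1[C@H]([C@H]([C@@H](CC1=O)O)O2)OC2(C)C | intermediate
6 | (4S,5R)-4,5-(isopropylidenedioxy)cyclohex-2-enone | C1[C@H]([C@H](C=CC1=O)O2)OC2(C)C | intermediate
7 | cyclopentadiene | C1C=CC=C1 | starting material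
8 | endo, anti cyclopentadiene adduct of 6 | C1[C@H]([C@H]([C@@H]2[C@@H]3C=C[C@H]([C@@H]2C1=O)C3)O4)OC4(C)C | intermediate
9 | endo-6-hydroxytricyclo[6.2.1.0²,⁷]undeca-4,9-dien-3-one (OH on convex face) | C1=C[C@@H](O)[C@@H]2[C@@H]3C=C[C@H]([C@@H]2C1=O)C3 | intermediate
10 | (2E,6E)-farnesyl bromide | BrC/C=C(\C)CC/C=C(\C)CCC=C(C)C | starting material
11 | 9 with farnesyl on the ring-fusion carbon α to C=O | C1=C[C@@H](O)[C@@H]2[C@@H]3C=C[C@H]([C@]2(C/C=C(\C)CC/C=C(\C)CCC=C(C)C)C1=O)C3 | intermediate
12 | ethylmagnesium bromide | CC[Mg]Br | starting material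
13 | 11 after conjugate ethyl addition (ethyl cis to OH) | C1[C@@H](CC)[C@@H](O)[C@@H]2[C@@H]3C=C[C@H]([C@]2(C/C=C(\C)CC/C=C(\C)CCC=C(C)C)C1=O)C3 | intermediate
14 | (4R,5R)-5-ethyl-4-hydroxy-2-farnesylcyclohex-2-enone | C1[C@@H](CC)[C@@H](O)C=C(C/C=C(\C)CC/C=C(\C)CCC=C(C)C)C1=O | intermediate
15 | tert-butyl hydroperoxide | CC(C)(C)OO | starting material
16 | (1R,4R,5R,6R)-4-ethyl-5-hydroxy-1-farnesyl-7-oxabicyclo[4.1.0]heptan-2-one | C1[C@@H](CC)[C@@H](O)[C@H]2O[C@@]2(C/C=C(\C)CC/C=C(\C)CCC=C(C)C)C1=O | intermediate
17 | CID44566894 | CCC1=CC(=O)[C@]2(C/C=C(\C)CC/C=C(\C)CCC=C(C)C)O[C@@H]2[C@@H]1O | target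

## Summary

Total steps: 11. Longest linear sequence: 11 (from quinic acid).

Steps most likely to fail, each with a fallback that changes the approach:

- **Step 10 (syn-selective epoxidation).** It fixes the absolute configuration of the oxirane and rests on hydroxyl direction, which I have not verified for this exact substrate. Fallback: switch to electrophilic directed epoxidation. Luche-reduce 14 to the ene-1,4-diol, epoxidise with VO(acac)2/t-BuOOH (delivered by the allylic OH, farnesyl alkenes spared), oxidise and dehydrogenate to the epoxyquinone with IBX, then reduce the less hindered C4 carbonyl anti to the oxirane with DIBAL-H.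
- **Step 9 (retro-Diels–Alder at about 250 °C with a farnesyl chain and free carbinol).** Fallback: replace the cyclopentadiene mask with a thiophenol mask. PhSH adds to 6 with in-situ acetonide opening, ethyl is added by cuprate, and the mask is removed by sulfoxide elimination below 110 °C; farnesyl is then attached by α-iodination and Stille coupling.
- **Step 7 (C-alkylation of the hindered ring-fusion dienolate as a dianion).** Fallback: omit the alkylation. Take 9 through steps 8 and 9 to 5-ethyl-4-hydroxycyclohex-2-enone, then introduce farnesyl at C2 by α-iodination (I2, pyridine) and Stille coupling with farnesyltributylstannane to reach 14.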